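The cyclohexane of the hexahydrobenzofuran core (O1, C2, C3, C3a, C4–C7, C7a) is cut at C3a–C7a and C5–C6, leaving an acyclic ether in which O1 joins allylic C2 to a 3-alkoxybut-2-enal. One tin hydride operation closes both rings: the C3a vinyl radical (from the iodide) adds 5-exo to the enal carbon C7a, relaying the catalytically set C2 centre to the quaternary one, and the neopentyl C5 radical (from the slower bromide) adds 6-exo to the released C6 aldehyde. The feature exploited is dihydrofuran oxygen O1 as tether between C2 and C7a, plus quaternary C4. Oxidation/hydride reduction then sets C6; a C15 + C10 Wittig reaction completes the pentaene.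

Key step: step 7

Remark on numbering: atom numbers are those of the hexahydro-1-benzofuran core, O1, C2 (side chain), C3, C3a, C4 (gem-dimethyl), C5, C6 (carbinol), C7, C7a (angular methyl).
Remark on step 4: (R,R)-ProPhenol is assumed to deliver the (S)-carbinol 8; if the facial sense is the opposite, (S,S)-ProPhenol is used with no other change.

Step 1
Reactants: 1 3-bromo-2,2-dimethylpropan-1-ol
Product: 2 3-bromo-2,2-dimethylpropanal
Conditions: TEMPO (0.1 equiv), PhI(OAc)2 (1.1 equiv), CH2Cl2, rt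
Reagents that add atoms: none
Why: The oxoammonium (TEMPO) oxidation should stop cleanly at the non-enolisable neopentyl aldehyde and leave the primary bromide untouched.

Step 2
Reactants: 2 3-bromo-2,2-dimethylpropanal
Product: 3 4-bromo-3,3-dimethylbut-1-yne
Conditions: dimethyl (1-diazo-2-oxopropyl)phosphonate (1.3 equiv), K2CO3, MeOH, 0 °C to rt
Reagents that add atoms: dimethyl (1-diazo-2-oxopropyl)phosphonate, CC(=O)C(=[N+]=[N-])P(=O)(OC)OC
Why: Seyferth–Gilbert homologation with the Ohira–Bestmann reagent should convert the non-enolisable aldehyde into the terminal alkyne, the neopentyl bromide being inert to K2CO3/MeOH.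

Step 3
Reactants: 4 [(tert-butyldimethylsilyl)oxy]acetaldehyde; 5 2-(triphenylphosphoranylidene)propanal
Product: 6 (2E)-4-[(tert-butyldimethylsilyl)oxy]-2-methylbut-2-enal
Conditions: toluene, 80 °C
Reagents that add atoms: none
Why: Wittig olefination with a formyl-stabilised ylide should give the (E)-trisubstituted enal, and the conjugated product aldehyde should not react further.

Step 4
Reactants: 3 4-bromo-3,3-dimethylbut-1-yne; 6 (2E)-4-[(tert-butyldimethylsilyl)oxy]-2-methylbut-2-enal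
Product: 8 (2E,4S)-8-bromo-1-[(tert-butyldimethylsilyl)oxy]-3,7,7-trimethyloct-2-en-5-yn-4-ol, via alkynyl(methyl)zinc 7 (not isolated)
Conditions: Me2Zn (3 equiv), (R,R)-ProPhenol (0.2 equiv), Ph3P=O (0.4 equiv), toluene, 0 °C; aq. NH4Cl
Reagents that add atoms: none
Why: Dinuclear zinc ProPhenol-catalysed enantioselective alkynylation of an α,β-unsaturated aldehyde should set the carbinol centre (the future C2), the only stereocentre made by catalysis, by face-selective delivery of the zinc acetylide in the chiral dizinc pocket.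

Step 5
Reactants: 8 (2E,4S)-8-bromo-1-[(tert-butyldimethylsilyl)oxy]-3,7,7-trimethyloct-2-en-5-yn-4-ol
Product: 10 (2E,4R,5Z)-8-bromo-1-[(tert-butyldimethylsilyl)oxy]-6-iodo-3,7,7-trimethylocta-2,5-dien-4-ol, via cyclic sodium alkenylaluminate 9 (not isolated)
Conditions: NaAlH2(OCH2CH2OCH3)2 (1.5 equiv), THF, 0 °C to rt; then I2, −78 °C to 0 °C; aq. KNaC4H4O6
Reagents that add atoms: iodine, [I][I]
Why: Alkoxide-directed trans-hydroalumination of the propargylic alcohol places aluminium on the distal alkyne carbon in a five-membered aluminate, and iodinolysis with retention should give the (Z)-3-iodoallylic alcohol; the carbinol centre is not touched (its descriptor changes only by CIP priority).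

Step 6
Reactants: 10 (2E,4R,5Z)-8-bromo-1-[(tert-butyldimethylsilyl)oxy]-6-iodo-3,7,7-trimethylocta-2,5-dien-4-ol; 11 but-2-ynal
Product: 12 (2E)-3-{[(2E,4R,5Z)-8-bromo-1-[(tert-butyldimethylsilyl)oxy]-6-iodo-3,7,7-trimethylocta-2,5-dien-4-yl]oxy}but-2-enal
Conditions: DABCO (0.2 equiv), but-2-ynal (1.5 equiv), CH2Cl2, 0 °C to rt
Reagents that add atoms: none
Why: Amine-catalysed oxa-Michael addition of the secondary alcohol to the ynal should give the (E)-β-alkoxy enal; only the O–H bond reacts, so the carbinol configuration is kept.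

Step 7
Reactants: 12 (2E)-3-{[(2E,4R,5Z)-8-bromo-1-[(tert-butyldimethylsilyl)oxy]-6-iodo-3,7,7-trimethylocta-2,5-dien-4-yl]oxy}but-2-enal
Product: 14 (2R,6R,7aR)-2-{(2E)-4-[(tert-butyldimethylsilyl)oxy]but-2-en-2-yl}-4,4,7a-trimethyl-2,4,5,6,7,7a-hexahydro-1-benzofuran-6-ol, via monocyclic bromo aldehyde 13 (not isolated)
Conditions: Bu3SnH (2.3 equiv) and AIBN (0.3 equiv) added by syringe pump over 8 h, benzene (0.005 M in 12), 80 °C
Reagents that add atoms: none
Why: Bu3Sn• abstracts iodine from the vinyl iodide much faster than bromine from the neopentyl bromide, so the C3a σ-vinyl radical forms first and adds 5-exo-trig to the β-carbon of the alkoxy enal (new C3a–C7a bond, dihydrofuran ring); the α-formyl radical takes hydrogen from Bu3SnH to give aldehyde 13, after which bromine abstraction gives the neopentyl C5 radical, which adds 6-exo-trig to the aldehyde carbon (new C5–C6 bond, cyclohexane ring) and the alkoxy radical is quenched by Bu3SnH. The closest known reaction types are the vinyl-radical conjugate cyclisation onto β-alkoxyacrylates, used for cis-2,5-disubstituted oxolanes, and the 6-exo cyclisation of alkyl radicals onto aldehydes. The quaternary centre C7a is set by substrate control from C2: in the chair-like 5-exo transition state the C2 side chain is pseudo-equatorial and the exo-alkene carbon points outward, which places the C2 substituent and the C7 methylene cis and the methyl trans. C6 is expected mainly as the equatorial 6R alcohol (aldehyde oxygen away from the two syn-axial methyls), but this centre is not relied on because steps 8 and 9 reset it. The step needs the halide order (iodide/bromide rate gap, slow addition), 5-exo instead of 6-endo attack (polarised enal, β-carbon electrophilic) and ring closure of the neopentyl radical before its reduction (high dilution, gem-dimethyl effect, no β-hydrogen on C4).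

Step 8
Reactants: 14 (2R,6R,7aR)-2-{(2E)-4-[(tert-butyldimethylsilyl)oxy]but-2-en-2-yl}-4,4,7a-trimethyl-2,4,5,6,7,7a-hexahydro-1-benzofuran-6-ol
Product: 15 (2R,7aR)-2-{(2E)-4-[(tert-butyldimethylsilyl)oxy]but-2-en-2-yl}-4,4,7a-trimethyl-4,5,7,7a-tetrahydro-1-benzofuran-6(2H)-one
Conditions: Dess–Martin periodinane (1.3 equiv), pyridine, CH2Cl2, 0 °C to rt
Reagents that add atoms: none
Why: Dess–Martin oxidation under buffered, non-basic conditions should give the β-alkoxy ketone without retro-oxa-Michael ring opening and removes the unwanted C6 configuration.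

Step 9
Reactants: 15 (2R,7aR)-2-{(2E)-4-[(tert-butyldimethylsilyl)oxy]but-2-en-2-yl}-4,4,7a-trimethyl-4,5,7,7a-tetrahydro-1-benzofuran-6(2H)-one
Product: 16 (2R,6S,7aR)-2-{(2E)-4-[(tert-butyldimethylsilyl)oxy]but-2-en-2-yl}-4,4,7a-trimethyl-2,4,5,6,7,7a-hexahydro-1-benzofuran-6-ol
Conditions: LiBH(s-Bu)3 (1.2 equiv), THF, −78 °C; aq. NH4Cl
Reagents that add atoms: none
Why: In this substrate-controlled ketone reduction the bulky hydride should attack the face opposite the two syn-axial methyl groups (C7a–CH3, held axial by the ring fusion, and one C4–CH3), giving the axial 6S alcohol cis to the angular methyl, as in the reduction of 3,3,5-trimethylcyclohexanone.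

Step 10
Reactants: 16 (2R,6S,7aR)-2-{(2E)-4-[(tert-butyldimethylsilyl)oxy]but-2-en-2-yl}-4,4,7a-trimethyl-2,4,5,6,7,7a-hexahydro-1-benzofuran-6-ol
Product: 17 (2R,6S,7aR)-2-[(2E)-4-hydroxybut-2-en-2-yl]-4,4,7a-trimethyl-2,4,5,6,7,7a-hexahydro-1-benzofuran-6-ol
Conditions: Bu4NF (1.2 equiv), THF, 0 °C to rt
Reagents that add atoms: none
Why: Fluoride-mediated desilylation should free the primary allylic alcohol; no other fluoride- or base-labile group is present.

Step 11
Reactants: 17 (2R,6S,7aR)-2-[(2E)-4-hydroxybut-2-en-2-yl]-4,4,7a-trimethyl-2,4,5,6,7,7a-hexahydro-1-benzofuran-6-ol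
Product: 19 {(2E)-3-[(2R,6S,7aR)-6-hydroxy-4,4,7a-trimethyl-2,4,5,6,7,7a-hexahydro-1-benzofuran-2-yl]but-2-en-1-yl}triphenylphosphonium bromide, via allylic bromide 18 (not isolated)
Conditions: CBr4 (1.05 equiv), PPh3 (1.1 equiv), CH2Cl2, −20 °C; then PPh3 (1.5 equiv), rt
Reagents that add atoms: tetrabromomethane, BrC(Br)(Br)Br; triphenylphosphine, c1ccc(cc1)P(c1ccccc1)c1ccccc1
Why: Appel bromination should select the unhindered primary allylic alcohol over the axial secondary one, and the labile bromide is trapped at once by SN2 quaternisation of PPh3 under neutral conditions that do not ionise the allylic ether at C2.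

Step 12
Reactants: 19 {(2E)-3-[(2R,6S,7aR)-6-hydroxy-4,4,7a-trimethyl-2,4,5,6,7,7a-hexahydro-1-benzofuran-2-yl]but-2-en-1-yl}triphenylphosphonium bromide; 20 (2E,4E,6E)-2,7-dimethylocta-2,4,6-trienedial
Product: 22 (2E,4E,6E,8E,10E)-11-[(2R,6S,7aR)-6-hydroxy-4,4,7a-trimethyl-2,4,5,6,7,7a-hexahydro-1-benzofuran-2-yl]-2,7-dimethyldodeca-2,4,6,8,10-pentaenal, via phosphonium ylide 21 (not isolated)
Conditions: NaOMe (1.1 equiv), 20 (3 equiv), CH2Cl2/MeOH, 0 °C to rt, dark; then heptane, 80 °C
Reagents that add atoms: none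
Why: Wittig condensation of the semi-stabilised allylic ylide with excess dialdehyde should stop at the mono-adduct because the extended polyenal is less electrophilic than the dial, and any hindered Z isomer at the new double bond should relax thermally to the all-E polyene.

Step 13
Reactants: 22 (2E,4E,6E,8E,10E)-11-[(2R,6S,7aR)-6-hydroxy-4,4,7a-trimethyl-2,4,5,6,7,7a-hexahydro-1-benzofuran-2-yl]-2,7-dimethyldodeca-2,4,6,8,10-pentaenal
Product: 23 (2E,4E,6E,8E,10E)-11-[(2R,6S,7aR)-6-hydroxy-4,4,7a-trimethyl-2,4,5,6,7,7a-hexahydro-1-benzofuran-2-yl]-2,7-dimethyldodeca-2,4,6,8,10-pentaen-1-ol (CNP0239155.2)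
Conditions: NaBH4, MeOH/THF, 0 °C, dark
Reagents that add atoms: none
Why: NaBH4 should reduce the polyenal by 1,2-addition to the primary allylic alcohol without touching the polyene, the ether or the stereocentres.

Compound list
1 | 3-bromo-2,2-dimethylpropan-1-ol | OCC(C)(C)CBr | starting material
2 | 3-bromo-2,2-dimethylpropanal | O=CC(C)(C)CBr | intermediate
3 | 4-bromo-3,3-dimethylbut-1-yne | C#CC(C)(C)CBr | intermediate
4 | [(tert-butyldimethylsilyl)oxy]acetaldehyde | O=CCO[Si](C)(C)C(C)(C)C | starting material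
5 | 2-(triphenylphosphoranylidene)propanal | CC(C=O)=P(c1ccccc1)(c1ccccc1)c1ccccc1 | starting material
6 | (2E)-4-[(tert-butyldimethylsilyl)oxy]-2-methylbut-2-enal | O=C/C(C)=C/CO[Si](C)(C)C(C)(C)C | intermediate
7 | (4-bromo-3,3-dimethylbut-1-yn-1-yl)(methyl)zinc | C[Zn]C#CC(C)(C)CBr | intermediate
8 | (2E,4S)-8-bromo-1-[(tert-butyldimethylsilyl)oxy]-3,7,7-trimethyloct-2-en-5-yn-4-ol | C/C(=C\CO[Si](C)(C)C(C)(C)C)[C@H](O)C#CC(C)(C)CBr | intermediate
9 | sodium (5R)-3-(1-bromo-2-methylpropan-2-yl)-5-{(2E)-4-[(tert-butyldimethylsilyl)oxy]but-2-en-2-yl}-2,2-bis(2-methoxyethoxy)-2,5-dihydro-1,2-oxaluminol-2-uide | [Na+].C/C(=C\CO[Si](C)(C)C(C)(C)C)[C@H]1C=C(C(C)(C)CBr)[Al-](OCCOC)(OCCOC)O1 | intermediate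
10 | (2E,4R,5Z)-8-bromo-1-[(tert-butyldimethylsilyl)oxy]-6-iodo-3,7,7-trimethylocta-2,5-dien-4-ol | C/C(=C\CO[Si](C)(C)C(C)(C)C)[C@H](O)/C=C(\I)C(C)(C)CBr | intermediate
11 | but-2-ynal | CC#CC=O | starting material
12 | (2E)-3-{[(2E,4R,5Z)-8-bromo-1-[(tert-butyldimethylsilyl)oxy]-6-iodo-3,7,7-trimethylocta-2,5-dien-4-yl]oxy}but-2-enal | C/C(=C\CO[Si](C)(C)C(C)(C)C)[C@H](O/C(C)=C/C=O)/C=C(\I)C(C)(C)CBr | intermediate
13 | 2-[(2R,5R)-3-(1-bromo-2-methylpropan-2-yl)-5-{(2E)-4-[(tert-butyldimethylsilyl)oxy]but-2-en-2-yl}-2-methyl-2,5-dihydrofuran-2-yl]acetaldehyde | C/C(=C\CO[Si](C)(C)C(C)(C)C)[C@H]1C=C(C(C)(C)CBr)[C@@](C)(CC=O)O1 | intermediate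
14 | (2R,6R,7aR)-2-{(2E)-4-[(tert-butyldimethylsilyl)oxy]but-2-en-2-yl}-4,4,7a-trimethyl-2,4,5,6,7,7a-hexahydro-1-benzofuran-6-ol | C/C(=C\CO[Si](C)(C)C(C)(C)C)[C@H]1C=C2C(C)(C)C[C@@H](O)C[C@@]2(C)O1 | intermediate
15 | (2R,7aR)-2-{(2E)-4-[(tert-butyldimethylsilyl)oxy]but-2-en-2-yl}-4,4,7a-trimethyl-4,5,7,7a-tetrahydro-1-benzofuran-6(2H)-one | C/C(=C\CO[Si](C)(C)C(C)(C)C)[C@H]1C=C2C(C)(C)CC(=O)C[C@@]2(C)O1 | intermediate
16 | (2R,6S,7aR)-2-{(2E)-4-[(tert-butyldimethylsilyl)oxy]but-2-en-2-yl}-4,4,7a-trimethyl-2,4,5,6,7,7a-hexahydro-1-benzofuran-6-ol | C/C(=C\CO[Si](C)(C)C(C)(C)C)[C@H]1C=C2C(C)(C)C[C@H](O)C[C@@]2(C)O1 | intermediate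
17 | (2R,6S,7aR)-2-[(2E)-4-hydroxybut-2-en-2-yl]-4,4,7a-trimethyl-2,4,5,6,7,7a-hexahydro-1-benzofuran-6-ol | C/C(=C\CO)[C@H]1C=C2C(C)(C)C[C@H](O)C[C@@]2(C)O1 | intermediate
18 | (2R,6S,7aR)-2-[(2E)-4-bromobut-2-en-2-yl]-4,4,7a-trimethyl-2,4,5,6,7,7a-hexahydro-1-benzofuran-6-ol | C/C(=C\CBr)[C@H]1C=C2C(C)(C)C[C@H](O)C[C@@]2(C)O1 | intermediate
19 | {(2E)-3-[(2R,6S,7aR)-6-hydroxy-4,4,7a-trimethyl-2,4,5,6,7,7a-hexahydro-1-benzofuran-2-yl]but-2-en-1-yl}triphenylphosphonium bromide | C/C(=C\C[P+](c1ccccc1)(c1ccccc1)c1ccccc1)[C@H]1C=C2C(C)(C)C[C@H](O)C[C@@]2(C)O1.[Br-] | intermediate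
20 | (2E,4E,6E)-2,7-dimethylocta-2,4,6-trienedial | O=C/C(C)=C/C=C/C=C(\C)C=O | starting material
21 | (2R,6S,7aR)-4,4,7a-trimethyl-2-[(2E)-4-(triphenylphosphoranylidene)but-2-en-2-yl]-2,4,5,6,7,7a-hexahydro-1-benzofuran-6-ol | C/C(=C\C=P(c1ccccc1)(c1ccccc1)c1ccccc1)[C@H]1C=C2C(C)(C)C[C@H](O)C[C@@]2(C)O1 | intermediate
22 | (2E,4E,6E,8E,10E)-11-[(2R,6S,7aR)-6-hydroxy-4,4,7a-trimethyl-2,4,5,6,7,7a-hexahydro-1-benzofuran-2-yl]-2,7-dimethyldodeca-2,4,6,8,10-pentaenal | CC(/C=C/C=C(\C)[C@H]1C=C2C(C)(C)C[C@H](O)C[C@@]2(C)O1)=C\C=C\C=C(/C)C=O | intermediate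
23 | (2E,4E,6E,8E,10E)-11-[(2R,6S,7aR)-6-hydroxy-4,4,7a-trimethyl-2,4,5,6,7,7a-hexahydro-1-benzofuran-2-yl]-2,7-dimethyldodeca-2,4,6,8,10-pentaen-1-ol | CC(/C=C/C=C(\C)[C@H]1C=C2C(C)(C)C[C@H](O)C[C@@]2(C)O1)=C\C=C\C=C(/C)CO | target

Total step count: 13. Longest linear sequence: 12 steps (steps 1, 2, 4 to 13); step 3 is a one-step side branch.

Steps most likely to fail

Step 7. The neopentyl bromide may lose bromine and be reduced before the first ring has closed, the vinyl or neopentyl radical may be reduced before it cyclises, or the vinyl radical may attack the wrong face of the enal at C7a. The fallback sets out from 12 and separates the two closures, making the first one by palladium instead of a radical: Pd(OAc)2, PPh3 and HCO2Na in DMF at 60 °C (reductive Heck reaction, 5-exo carbopalladation of the enal and formate reduction of the palladium enolate; the neopentyl bromide does not add oxidatively under these conditions) should give the monocyclic bromo aldehyde 13, which is now isolated. Bu3SnH/AIBN in dilute benzene at 80 °C then closes the cyclohexane by the 6-exo radical addition to the aldehyde and the route is rejoined at 14. This fallback makes no compound outside the list (F0).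

Step 6. Conjugate addition of the hindered bis-allylic alcohol to the β-methyl ynal may be slow and be overtaken by hemiacetal formation and oligomerisation of the ynal. The fallback sets out from 10: its sodium alkoxide (NaH, 0.2 equiv, THF, 0 °C) adds to ethyl but-2-ynoate to give ethyl (2E)-3-{[(2E,4R,5Z)-8-bromo-1-[(tert-butyldimethylsilyl)oxy]-6-iodo-3,7,7-trimethylocta-2,5-dien-4-yl]oxy}but-2-enoate F1; i-Bu2AlH (CH2Cl2, −78 °C) reduces the ester to (2E)-3-{[(2E,4R,5Z)-8-bromo-1-[(tert-butyldimethylsilyl)oxy]-6-iodo-3,7,7-trimethylocta-2,5-dien-4-yl]oxy}but-2-en-1-ol F2; MnO2 (CH2Cl2, rt) oxidises the allylic alcohol and the route is rejoined at 12.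

Step 12. The ylide may condense a second time on the product aldehyde or give an unselective geometry at the new double bond. The fallback sets out from 17: bromide 18 is made as in the first half of step 11 and heated with P(OEt)3 (90 °C, Arbuzov reaction) in place of PPh3 to give diethyl {(2E)-3-[(2R,6S,7aR)-6-hydroxy-4,4,7a-trimethyl-2,4,5,6,7,7a-hexahydro-1-benzofuran-2-yl]but-2-en-1-yl}phosphonate F3. Deprotonation with NaN(SiMe3)2 (2.1 equiv, THF, −78 °C) and addition to excess 20 (Horner–Wadsworth–Emmons reaction, E-selective, the stabilised carbanion discriminating better between dial and product aldehyde) rejoins the route at 22.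

Further compounds
F0 | step 7 | none | none
F1 | step 6 | ethyl (2E)-3-{[(2E,4R,5Z)-8-bromo-1-[(tert-butyldimethylsilyl)oxy]-6-iodo-3,7,7-trimethylocta-2,5-dien-4-yl]oxy}but-2-enoate | C/C(=C\CO[Si](C)(C)C(C)(C)C)[C@H](O/C(C)=C/C(=O)OCC)/C=C(\I)C(C)(C)CBr
F2 | step 6 | (2E)-3-{[(2E,4R,5Z)-8-bromo-1-[(tert-butyldimethylsilyl)oxy]-6-iodo-3,7,7-trimethylocta-2,5-dien-4-yl]oxy}but-2-en-1-ol | C/C(=C\CO[Si](C)(C)C(C)(C)C)[C@H](O/C(C)=C/CO)/C=C(\I)C(C)(C)CBr
F3 | step 12 | diethyl {(2E)-3-[(2R,6S,7aR)-6-hydroxy-4,4,7a-trimethyl-2,4,5,6,7,7a-hexahydro-1-benzofuran-2-yl]but-2-en-1-yl}phosphonate | C/C(=C\CP(=O)(OCC)OCC)[C@H]1C=C2C(C)(C)C[C@H](O)C[C@@]2(C)O1
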